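**Plan**
1. Ring numbering: C1 carries the propyl chain, C3 and C4 the hydroxyls, C5 the methoxyl. The retrosynthesis cuts the stearate C–O bond, then the chain bond between the benzylic carbon and its neighbour (olefination of an aryl aldehyde derived from a benzoate), then ring bonds C1–C2 and C5–C6.
2. Enabling feature: C2–C3–C4–C5 with oxygens on C3 and C4 is a masked 3,4-dialkoxyfuran, and the C5 oxygen is the furan oxygen; C1 and C6 come from methyl propiolate. That oxygen emerges as the only free phenol beside two benzyl ethers, so it alone is methylated.
3. Forward: the furan ring is made first (diglycolate–oxalate condensation, benzylation, saponification, decarboxylation); the benzene ring then arises from it by Diels–Alder addition and opening of the oxygen bridge.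
4. The chain is grown on the ester carbon (reduction, oxidation–Wittig, alkene reduction, ester reduction), the alcohol is stearoylated, and the benzyl ethers are removed last.
5. Stereochemistry: the target has no stereocentre; the bridgehead centres of the racemic cycloadduct vanish on aromatisation and the alkene geometry of the cinnamate is erased by reduction.

Key step: step 5

**Step 1**
Reactants: 1 dimethyl diglycolate; 2 dimethyl oxalate
Product: 3 dimethyl 3,4-dihydroxyfuran-2,5-dicarboxylate
Conditions: NaOMe (2.5 equiv), MeOH, reflux; then aq. HCl
Reagents that add atoms: none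
Why: A double Claisen condensation of the Hinsberg type joins both α-methylene carbons of 1 to the two carbonyls of 2, and the furan should be driven to completion as its doubly deprotonated aromatic dienolate before acidification.

**Step 2**
Reactants: 3 dimethyl 3,4-dihydroxyfuran-2,5-dicarboxylate
Product: 4 dimethyl 3,4-bis(benzyloxy)furan-2,5-dicarboxylate
Conditions: BnBr (2.4 equiv), K2CO3, DMF, 60 °C
Reagents that add atoms: benzyl bromide, BrCc1ccccc1
Why: Williamson ether synthesis; the two enolic hydroxyls are acidified by the flanking esters, so carbonate deprotonates them and they should be O-benzylated by SN2 displacement.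

**Step 3**
Reactants: 4 dimethyl 3,4-bis(benzyloxy)furan-2,5-dicarboxylate
Product: 5 3,4-bis(benzyloxy)furan-2,5-dicarboxylic acid
Conditions: NaOH, THF/MeOH/H2O, reflux; then aq. HCl
Reagents that add atoms: sodium hydroxide, [Na+].[OH-]
Why: Ester saponification by acyl substitution with hydroxide; benzyl ethers are inert to aqueous base and the diacid should precipitate on acidification.

**Step 4**
Reactants: 5 3,4-bis(benzyloxy)furan-2,5-dicarboxylic acid
Product: 6 3,4-bis(benzyloxy)furan
Conditions: Cu powder (0.3 equiv), quinoline, 190–200 °C, under N2
Reagents that add atoms: none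
Why: Copper-mediated thermal protodecarboxylation of furan-2-carboxylic acids through furyl–copper intermediates, the standard exit from Hinsberg-type furan diesters to 3,4-dialkoxyfurans, should remove both carboxyl groups.

**Step 5**
Reactants: 6 3,4-bis(benzyloxy)furan; 7 methyl propiolate
Product: 9 methyl 3,4-bis(benzyloxy)-5-hydroxybenzoate, via oxanorbornadiene 8 (not isolated)
Conditions: Me2AlCl (1.2 equiv), CH2Cl2, −78 to 0 °C; then 1 M HCl
Reagents that add atoms: none
Why: Me2AlCl binds the ester carbonyl of 7 and lowers its LUMO, so the electron-rich diene 6 should add across the alkyne in a concerted, asynchronous [4+2] cycloaddition (Lewis-acid-promoted furan–alkyne Diels–Alder reaction) that forms C1–C2 and C5–C6 and gives 8. The six-membered carbocycle closes in this single intermolecular cycloaddition, leaving the furan oxygen as a one-atom bridge between C2 and C5. The same Lewis acid then ionises the C2–O bond, the one at the bridgehead next to the ester-bearing C1, because the resulting pentadienyl cation keeps C1 at a node and places charge on the benzyloxy-bearing C4, whereas breaking C5–O would put charge on C1 itself; loss of the C5 proton then aromatises the ring, as in the known acid-induced isomerisation of 7-oxanorbornadienes to phenols. The only selectivity needed is this direction of opening (hydroxyl meta, not ortho, to the ester), secured by the ester; the cycloaddition has no regiochemical issue because 6 is symmetrical. No stereocentre is created in the product, since the two bridgehead centres of racemic 8 are erased on aromatisation. Low temperature and a single equivalent of a mild alkylaluminium halide are chosen to favour cycloaddition over conjugate addition of the furan α-carbon and to spare the benzyl ethers.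

**Step 6**
Reactants: 9 methyl 3,4-bis(benzyloxy)-5-hydroxybenzoate
Product: 10 methyl 3,4-bis(benzyloxy)-5-methoxybenzoate
Conditions: MeI, K2CO3, acetone, reflux
Reagents that add atoms: iodomethane, CI
Why: Williamson O-methylation of the only free phenol; the other two oxygens are already benzyl ethers, so no site selectivity is required.

**Step 7**
Reactants: 10 methyl 3,4-bis(benzyloxy)-5-methoxybenzoate
Product: 11 [3,4-bis(benzyloxy)-5-methoxyphenyl]methanol
Conditions: LiAlH4, THF, 0 °C
Reagents that add atoms: none
Why: Hydride reduction of an aryl ester to the benzylic alcohol; aryl benzyl and methyl ethers are untouched by LiAlH4.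

**Step 8**
Reactants: 11 [3,4-bis(benzyloxy)-5-methoxyphenyl]methanol; 12 methyl (triphenylphosphoranylidene)acetate
Product: 14 methyl (E)-3-[3,4-bis(benzyloxy)-5-methoxyphenyl]prop-2-enoate, via aryl aldehyde 13 (not isolated)
Conditions: MnO2 (10 equiv), toluene, reflux
Reagents that add atoms: none
Why: Tandem benzylic oxidation–Wittig olefination; MnO2 should oxidise the electron-rich benzylic alcohol to aldehyde 13, which the stabilised ylide traps in the same flask, mainly as the E-alkene, whose geometry is irrelevant because the alkene is reduced next.

**Step 9**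
Reactants: 14 methyl (E)-3-[3,4-bis(benzyloxy)-5-methoxyphenyl]prop-2-enoate
Product: 15 methyl 3-[3,4-bis(benzyloxy)-5-methoxyphenyl]propanoate
Conditions: NiCl2·6H2O (0.3 equiv), NaBH4 (3 equiv), MeOH/THF, 0 °C
Reagents that add atoms: none
Why: Nickel boride conjugate reduction; the boride formed from NiCl2 and NaBH4 should saturate the cinnamate C=C while leaving the ester and the aryl benzyl ethers, and methanol as co-solvent matches the methyl ester so that ester exchange is of no consequence.

**Step 10**
Reactants: 15 methyl 3-[3,4-bis(benzyloxy)-5-methoxyphenyl]propanoate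
Product: 16 3-[3,4-bis(benzyloxy)-5-methoxyphenyl]propan-1-ol
Conditions: LiAlH4, THF, 0 °C
Reagents that add atoms: none
Why: Hydride reduction of the saturated ester to the primary alcohol, with the ethers again inert.

**Step 11**
Reactants: 16 3-[3,4-bis(benzyloxy)-5-methoxyphenyl]propan-1-ol; 17 stearoyl chloride
Product: 18 3-[3,4-bis(benzyloxy)-5-methoxyphenyl]propyl octadecanoate
Conditions: Et3N, DMAP (cat.), CH2Cl2, 0 °C to rt
Reagents that add atoms: none
Why: DMAP-catalysed acyl transfer from an acid chloride to the only hydroxyl in the molecule, a primary alcohol, is a standard esterification.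

**Step 12**
Reactants: 18 3-[3,4-bis(benzyloxy)-5-methoxyphenyl]propyl octadecanoate
Product: 19 3-(3,4-dihydroxy-5-methoxyphenyl)propyl octadecanoate (target)
Conditions: H2 (1 atm), 10% Pd/C, EtOAc, rt; filtration under N2
Reagents that add atoms: none
Why: Catalytic hydrogenolysis of the two aryl benzyl ethers should release the catechol, while the saturated alkyl ester and the aryl methyl ether are inert; the neutral, non-nucleophilic solvent avoids acyl migration or transesterification.

**Compound list**
1 | dimethyl diglycolate (dimethyl 2,2'-oxydiacetate) | COC(=O)COCC(=O)OC | starting material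
2 | dimethyl oxalate | COC(=O)C(=O)OC | starting material
3 | dimethyl 3,4-dihydroxyfuran-2,5-dicarboxylate | COC(=O)c1oc(C(=O)OC)c(O)c1O | intermediate
4 | dimethyl 3,4-bis(benzyloxy)furan-2,5-dicarboxylate | COC(=O)c1oc(C(=O)OC)c(OCc2ccccc2)c1OCc1ccccc1 | intermediate
5 | 3,4-bis(benzyloxy)furan-2,5-dicarboxylic acid | OC(=O)c1oc(C(O)=O)c(OCc2ccccc2)c1OCc1ccccc1 | intermediate
6 | 3,4-bis(benzyloxy)furan | c1occ(OCc2ccccc2)c1OCc1ccccc1 | intermediate
7 | methyl propiolate | C#CC(=O)OC | starting material
8 | methyl 5,6-bis(benzyloxy)-7-oxabicyclo[2.2.1]hepta-2,5-diene-2-carboxylate (racemic) | COC(=O)C1=CC2OC1C(OCc1ccccc1)=C2OCc1ccccc1 | intermediate (not isolated)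
9 | methyl 3,4-bis(benzyloxy)-5-hydroxybenzoate | COC(=O)c1cc(O)c(OCc2ccccc2)c(OCc2ccccc2)c1 | intermediate
10 | methyl 3,4-bis(benzyloxy)-5-methoxybenzoate | COC(=O)c1cc(OC)c(OCc2ccccc2)c(OCc2ccccc2)c1 | intermediate
11 | [3,4-bis(benzyloxy)-5-methoxyphenyl]methanol | OCc1cc(OC)c(OCc2ccccc2)c(OCc2ccccc2)c1 | intermediate
12 | methyl (triphenylphosphoranylidene)acetate | COC(=O)C=P(c1ccccc1)(c1ccccc1)c1ccccc1 | starting material
13 | 3,4-bis(benzyloxy)-5-methoxybenzaldehyde | O=Cc1cc(OC)c(OCc2ccccc2)c(OCc2ccccc2)c1 | intermediate (not isolated)
14 | methyl (E)-3-[3,4-bis(benzyloxy)-5-methoxyphenyl]prop-2-enoate | COC(=O)/C=C/c1cc(OC)c(OCc2ccccc2)c(OCc2ccccc2)c1 | intermediate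
15 | methyl 3-[3,4-bis(benzyloxy)-5-methoxyphenyl]propanoate | COC(=O)CCc1cc(OC)c(OCc2ccccc2)c(OCc2ccccc2)c1 | intermediate
16 | 3-[3,4-bis(benzyloxy)-5-methoxyphenyl]propan-1-ol | OCCCc1cc(OC)c(OCc2ccccc2)c(OCc2ccccc2)c1 | intermediate
17 | stearoyl chloride (octadecanoyl chloride) | CCCCCCCCCCCCCCCCCC(=O)Cl | starting material
18 | 3-[3,4-bis(benzyloxy)-5-methoxyphenyl]propyl octadecanoate | CCCCCCCCCCCCCCCCCC(=O)OCCCc1cc(OC)c(OCc2ccccc2)c(OCc2ccccc2)c1 | intermediate
19 | 3-(3,4-dihydroxy-5-methoxyphenyl)propyl octadecanoate | CCCCCCCCCCCCCCCCCC(=O)OCCCc1cc(O)c(O)c(OC)c1 | target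

**Total step count:** 12
**Longest linear sequence:** 12 steps (from 1 and 2 to 19)

**Steps most likely to fail**

Step 5. The aluminium-bound propiolate may be attacked by the furan α-carbon in a conjugate, Friedel–Crafts-type addition instead of the cycloaddition. The bridge may also open partly in the ortho sense, or the Lewis acid may start to cleave a benzyl ether. The fallback keeps the same two ring bonds but uses an alkene dienophile and a base-induced opening whose direction is fixed by the ester. It sets out from 6, which would be combined with methyl acrylate (ZnI2 cat., neat, rt) to give methyl 5,6-bis(benzyloxy)-7-oxabicyclo[2.2.1]hept-5-ene-2-carboxylate F1 as an endo/exo mixture. LiHMDS in THF at −78 °C should deprotonate the ester α-carbon and expel the bridge oxygen from the adjacent bridgehead, giving methyl 3,4-bis(benzyloxy)-5-hydroxycyclohexa-1,3-diene-1-carboxylate F2, whose hydroxyl can only sit meta to the ester. Prompt oxidation of this allylic alcohol with MnO2 in CH2Cl2, before it can dehydrate, would give methyl 3,4-bis(benzyloxy)-5-oxocyclohexa-1,3-diene-1-carboxylate F3, which should tautomerise at once to the phenol. The fallback comes back to the route at 9.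

Step 4. The electron-rich furan may decompose or polymerise at about 200 °C, or the second carboxyl may be lost incompletely. The fallback replaces thermal protodecarboxylation by ipso-halogenation and reductive dehalogenation at low temperature. It sets out from 5, which would undergo double bromodecarboxylation with NBS (2 equiv) and LiOAc in aqueous MeCN to give 3,4-bis(benzyloxy)-2,5-dibromofuran F4. Bromine–lithium exchange with n-BuLi in THF at −78 °C and quenching with MeOH should then deliver the furan. The fallback comes back to the route at 6.

Step 9. Nickel boride may begin to hydrogenolyse the aryl benzyl ethers, or the conjugate reduction may stall short of full conversion. The fallback avoids the alkene altogether, bypasses steps 8 and 9, and builds the saturated chain by malonate homologation. It sets out from 11, which would be converted with PBr3 in Et2O at 0 °C into 1,2-bis(benzyloxy)-5-(bromomethyl)-3-methoxybenzene F5. Alkylation of sodium dimethyl malonate (NaH, THF) would give dimethyl 2-[3,4-bis(benzyloxy)-5-methoxybenzyl]malonate F6. Krapcho demethoxycarbonylation (LiCl, wet DMSO, 150 °C) should then remove one ester group. The fallback comes back to the route at 15.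

**Further compounds**
F1 | step 5 | methyl 5,6-bis(benzyloxy)-7-oxabicyclo[2.2.1]hept-5-ene-2-carboxylate (racemic, endo/exo mixture) | COC(=O)C1CC2OC1C(OCc1ccccc1)=C2OCc1ccccc1
F2 | step 5 | methyl 3,4-bis(benzyloxy)-5-hydroxycyclohexa-1,3-diene-1-carboxylate (racemic) | COC(=O)C1=CC(OCc2ccccc2)=C(OCc2ccccc2)C(O)C1
F3 | step 5 | methyl 3,4-bis(benzyloxy)-5-oxocyclohexa-1,3-diene-1-carboxylate | COC(=O)C1=CC(OCc2ccccc2)=C(OCc2ccccc2)C(=O)C1
F4 | step 4 | 3,4-bis(benzyloxy)-2,5-dibromofuran | Brc1oc(Br)c(OCc2ccccc2)c1OCc1ccccc1
F5 | step 9 | 1,2-bis(benzyloxy)-5-(bromomethyl)-3-methoxybenzene | BrCc1cc(OC)c(OCc2ccccc2)c(OCc2ccccc2)c1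
F6 | step 9 | dimethyl 2-[3,4-bis(benzyloxy)-5-methoxybenzyl]malonate | COC(=O)C(Cc1cc(OC)c(OCc2ccccc2)c(OCc2ccccc2)c1)C(=O)OC
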